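**Assumption:** 2‑methoxyprop‑2‑yl hydroperoxide (8) is not a catalogue reagent, so its one‑step preparation is counted. Dioxane locants follow the target throughout (C3 = ring CH carrying the propanoate arm, C6 = quaternary ring carbon).

## Retrosynthetic overview

1. Target 27 ⇐ diimide saturation of the side‑chain alkene of dienone 26 ⇐ Horner–Wadsworth–Emmons union (penultimate step) of α‑peroxy aldehyde 16 (C10, all three stereocentres) with enone phosphonate 25 (C10 ring unit).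
2. 16 ⇐ dioxane diol 12 (vinyl → CO2Me, glycol cleavage → CHO); the 1,2‑dioxane is closed by acid‑triggered 6‑exo attack of a C3 hydroperoxide on a Sharpless epoxide, with inversion at C6.
3. C3–OO ⇐ SN2 (inversion) on the mesylate of an anti‑crotylation product; the (E)‑trisubstituted alkene ⇐ carbocupration of methyl but‑2‑ynoate.
4. 25 ⇐ Stork–Danheiser transposition on the vinylogous ester of 2,4,4‑trimethylcyclohexane‑1,3‑dione, itself from 3‑methylbutan‑2‑one + methyl acrylate and C‑methylation.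
5. Ring order: the carbocycle (east) and the 1,2‑dioxane (west) are each completed before the union; no ring is formed afterwards.

## Route

### West fragment (aldehyde 16)

**Step 1**
Reactants: 1 2‑(2‑bromoethyl)‑1,3‑dioxolane; 2 methyl but‑2‑ynoate
Product: 3 methyl (2E)‑5‑(1,3‑dioxolan‑2‑yl)‑3‑methylpent‑2‑enoate
Conditions: 1, Mg, THF, ≤25 °C; CuBr·SMe2 (1 equiv), THF/Me2S, −78 °C; then 2, −78 °C; MeOH/NH4Cl quench at −78 °C
Reagents that add atoms: none
Why: syn‑carbocupration of the ynoate and cold protonation with retention give the (E)‑β‑methyl enoate (chain trans to CO2Me).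

**Step 2**
Reactants: 3
Product: 4 methyl (2E)‑3‑methyl‑6‑oxohex‑2‑enoate
Conditions: 2 M HCl, THF, rt
Reagents that add atoms: water, O
Why: acid‑catalysed acetal hydrolysis; the conjugated ester is untouched.

**Step 3**
Reactants: 4
Product: 5 methyl (2E,6R,7S)‑6‑hydroxy‑3,7‑dimethylnona‑2,8‑dienoate
Conditions: trans‑2‑butene, n‑BuLi, KOt‑Bu, THF, −78 → −45 °C; (−)‑Ipc2BOMe [(+)‑α‑pinene series], −78 °C; BF3·OEt2; then 4, −78 °C; NaBO3·4H2O work‑up
Reagents that add atoms: (E)‑crotyldiisopinocampheylborane, C/C=C/CB(C1CC2CC(C1C)C2(C)C)C1CC2CC(C1C)C2(C)C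
Why: Brown crotylboration through a chair transition state; the (E)‑crotyl geometry gives the anti adduct and the Ipc groups direct si‑face attack, setting C6 (R) and C7 (S). The aldehyde reacts chemoselectively over the enoate.

**Step 4**
Reactants: 5
Product: 6 methyl (2E,6R,7S)‑6‑(methanesulfonyloxy)‑3,7‑dimethylnona‑2,8‑dienoate
Conditions: MsCl, Et3N, CH2Cl2, 0 °C
Reagents that add atoms: methanesulfonyl chloride, CS(Cl)(=O)=O
Why: O‑sulfonylation with retention, activating the carbinol for displacement.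

**Step 5**
Reactants: 7 2,3‑dimethylbut‑2‑ene
Product: 8 2‑methoxypropan‑2‑yl hydroperoxide
Conditions: O3, MeOH/CH2Cl2, −78 °C; concentrate cold (acetone by‑product removed)
Reagents that add atoms: ozone, O=[O+][O-]; methanol, CO
Why: Criegee ozonolysis; methanol traps the acetone carbonyl oxide as the α‑methoxy hydroperoxide.

**Step 6**
Reactants: 6; 8
Product: 9 methyl (2E,6S,7S)‑6‑[(2‑methoxypropan‑2‑yl)peroxy]‑3,7‑dimethylnona‑2,8‑dienoate
Conditions: 8 (3 equiv), CsOH·H2O (1.2 equiv), DMF, 0 °C → rt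
Reagents that add atoms: none
Why: SN2 displacement by the weakly basic α‑effect peroxide anion inverts the carbinol carbon (R → S), giving the future ring C3 configuration.

**Step 7**
Reactants: 9
Product: 10 (2E,6S,7S)‑6‑[(2‑methoxypropan‑2‑yl)peroxy]‑3,7‑dimethylnona‑2,8‑dien‑1‑ol
Conditions: DIBAL‑H (2.5 equiv), CH2Cl2, −78 °C; Rochelle salt
Reagents that add atoms: none
Why: 1,2‑reduction of the enoate to the allylic alcohol; the peroxyketal is inert to DIBAL at −78 °C.

**Step 8**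
Reactants: 10
Product: 11 [(2R,3R)‑3‑{(3S,4S)‑3‑[(2‑methoxypropan‑2‑yl)peroxy]‑4‑methylhex‑5‑en‑1‑yl}‑3‑methyloxiran‑2‑yl]methanol
Conditions: Ti(Oi‑Pr)4, D‑(−)‑diethyl tartrate, t‑BuOOH, 4 Å MS, CH2Cl2, −20 °C
Reagents that add atoms: tert‑butyl hydroperoxide, CC(C)(C)OO
Why: Sharpless asymmetric epoxidation is reagent‑controlled; geraniol‑type (E)‑alcohols give the (2S,3S) epoxide with L‑(+)‑tartrate, so D‑(−)‑tartrate gives (2R,3R). Only the allylic alkene reacts.

**Step 9**
Reactants: 11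
Product: 12 (1R)‑1‑{(3S,6S)‑6‑[(2S)‑but‑3‑en‑2‑yl]‑3‑methyl‑1,2‑dioxan‑3‑yl}ethane‑1,2‑diol
Conditions: CSA (10 mol %), MeOH (5 equiv), CH2Cl2, 0 °C → rt
Reagents that add atoms: none
Why: acid transfers the ketal to MeOH and the freed hydroperoxide opens the protonated epoxide 6‑exo at the tertiary carbon with inversion, fixing the quaternary centre (Me cis, glycol arm trans to the C3 side chain).

**Step 10**
Reactants: 12
Product: 13 (2R)‑2‑{(3S,6S)‑6‑[(1R)‑1,2‑dihydroxyethyl]‑6‑methyl‑1,2‑dioxan‑3‑yl}propanal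
Conditions: O3, pyridine (3 equiv), CH2Cl2, −78 °C; used crude
Reagents that add atoms: ozone, O=[O+][O-]
Why: pyridine‑mediated reductive ozonolysis of the only remaining alkene gives the aldehyde without a reductant that could attack the O–O bond.

**Step 11**
Reactants: 13
Product: 14 (2R)‑2‑{(3S,6S)‑6‑[(1R)‑1,2‑dihydroxyethyl]‑6‑methyl‑1,2‑dioxan‑3‑yl}propanoic acid
Conditions: NaClO2, NaH2PO4, 2‑methyl‑2‑butene, t‑BuOH/H2O, 0 °C
Reagents that add atoms: sodium chlorite, [Na+].[O-]Cl=O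
Why: Pinnick oxidation under buffered acidic conditions avoids epimerisation or β‑elimination at C2 and leaves the diol and peroxide alone.

**Step 12**
Reactants: 14
Product: 15 methyl (2R)‑2‑{(3S,6S)‑6‑[(1R)‑1,2‑dihydroxyethyl]‑6‑methyl‑1,2‑dioxan‑3‑yl}propanoate
Conditions: TMSCHN2, MeOH/PhMe, 0 °C
Reagents that add atoms: trimethylsilyldiazomethane, C[Si](C)(C)C=[N+]=[N-]
Why: neutral O‑methylation of the acid; no base touches the β‑peroxy ester.

**Step 13**
Reactants: 15
Product: 16 methyl (2R)‑2‑[(3S,6S)‑6‑formyl‑6‑methyl‑1,2‑dioxan‑3‑yl]propanoate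
Conditions: NaIO4, THF/pH 7 buffer, 0 °C → rt
Reagents that add atoms: none
Why: Malaprade glycol cleavage excises the terminal CH2OH carbon and leaves a non‑enolisable α‑peroxy aldehyde.

### East fragment (phosphonate 25)

**Step 14**
Reactants: 17 3‑methylbutan‑2‑one; 18 methyl acrylate
Product: 19 4,4‑dimethylcyclohexane‑1,3‑dione
Conditions: KOt‑Bu, THF, 0 °C → rt; aq. HCl
Reagents that add atoms: none
Why: Michael addition of the more substituted enolate, then intramolecular Claisen condensation of the methyl ketone onto the ester.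

**Step 15**
Reactants: 19
Product: 20 2,4,4‑trimethylcyclohexane‑1,3‑dione
Conditions: MeI, K2CO3, acetone, reflux
Reagents that add atoms: iodomethane, CI
Why: C‑alkylation of the 1,3‑dione enolate at C2.

**Step 16**
Reactants: 20
Product: 21 3‑isobutoxy‑2,6,6‑trimethylcyclohex‑2‑en‑1‑one
Conditions: i‑BuOH, p‑TsOH (cat.), PhMe, reflux, Dean–Stark
Reagents that add atoms: isobutanol, CC(C)CO
Why: vinylogous ester formation occurs at the less hindered carbonyl, leaving the ketone next to CMe2 free.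

**Step 17**
Reactants: 21
Product: 22 3‑[(methoxymethoxy)methyl]‑2,4,4‑trimethylcyclohex‑2‑en‑1‑one
Conditions: Bu3SnCH2OMOM, n‑BuLi, THF, −78 °C; add 21, −78 → 0 °C; then 1 M HCl, THF, rt
Reagents that add atoms: tributyl[(methoxymethoxy)methyl]stannane, CCCC[Sn](CCCC)(CCCC)COCOC
Why: Stork–Danheiser sequence: 1,2‑addition of the α‑alkoxy organolithium, then acid hydrolysis/dehydration transposes the enone so the new carbon sits next to CMe2.

**Step 18**
Reactants: 22
Product: 23 3‑(hydroxymethyl)‑2,4,4‑trimethylcyclohex‑2‑en‑1‑one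
Conditions: Me2BBr, CH2Cl2, −78 °C; aq. NaHCO3
Reagents that add atoms: none
Why: Lewis‑acid cleavage of the MOM acetal.

**Step 19**
Reactants: 23
Product: 24 3‑(bromomethyl)‑2,4,4‑trimethylcyclohex‑2‑en‑1‑one
Conditions: CBr4, PPh3, CH2Cl2, 0 °C
Reagents that add atoms: carbon tetrabromide, BrC(Br)(Br)Br
Why: Appel bromination of the primary allylic alcohol.

**Step 20**
Reactants: 24
Product: 25 diethyl [(2,6,6‑trimethyl‑3‑oxocyclohex‑1‑en‑1‑yl)methyl]phosphonate
Conditions: P(OEt)3, neat, 120 °C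
Reagents that add atoms: triethyl phosphite, CCOP(OCC)OCC
Why: Michaelis–Arbuzov reaction on the γ‑bromo enone, as for 4‑bromocrotonates.

### Union and finish

**Step 21**
Reactants: 16; 25
Product: 26 methyl (2R)‑2‑{(3S,6S)‑6‑methyl‑6‑[(E)‑2‑(2,6,6‑trimethyl‑3‑oxocyclohex‑1‑en‑1‑yl)ethenyl]‑1,2‑dioxan‑3‑yl}propanoate
Conditions: 25 (1.1 equiv), LiHMDS (1.05 equiv), THF, −78 °C; then 16, −78 → 0 °C
Reagents that add atoms: none
Why: vinylogous Horner–Wadsworth–Emmons olefination; the stabilised anion is too weakly basic to trigger retro‑oxa‑Michael opening and no stereocentre is touched.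

**Step 22**
Reactants: 26
Product: 27 methyl diacarnoate A, methyl (2R)‑2‑{(3S,6R)‑6‑methyl‑6‑[2‑(2,6,6‑trimethyl‑3‑oxocyclohex‑1‑en‑1‑yl)ethyl]‑1,2‑dioxan‑3‑yl}propanoate
Conditions: KO2C–N=N–CO2K (excess, portionwise), AcOH, MeOH/CH2Cl2, 0 °C → rt
Reagents that add atoms: none
Why: diimide reduces the disubstituted alkene but not the tetrasubstituted enone C=C, the ketone or the O–O bond; the C6 descriptor changes from S to R only through CIP priorities.

## Compound list

1 | 2‑(2‑bromoethyl)‑1,3‑dioxolane | BrCCC1OCCO1 | starting material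
2 | methyl but‑2‑ynoate | CC#CC(=O)OC | starting material
3 | methyl (2E)‑5‑(1,3‑dioxolan‑2‑yl)‑3‑methylpent‑2‑enoate | COC(=O)/C=C(\C)CCC1OCCO1 | intermediate
4 | methyl (2E)‑3‑methyl‑6‑oxohex‑2‑enoate | COC(=O)/C=C(\C)CCC=O | intermediate
5 | methyl (2E,6R,7S)‑6‑hydroxy‑3,7‑dimethylnona‑2,8‑dienoate | C=C[C@H](C)[C@H](O)CC/C(C)=C/C(=O)OC | intermediate
6 | methyl (2E,6R,7S)‑6‑(methanesulfonyloxy)‑3,7‑dimethylnona‑2,8‑dienoate | C=C[C@H](C)[C@H](OS(C)(=O)=O)CC/C(C)=C/C(=O)OC | intermediate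
7 | 2,3‑dimethylbut‑2‑ene | CC(C)=C(C)C | starting material
8 | 2‑methoxypropan‑2‑yl hydroperoxide | COC(C)(C)OO | intermediate
9 | methyl (2E,6S,7S)‑6‑[(2‑methoxypropan‑2‑yl)peroxy]‑3,7‑dimethylnona‑2,8‑dienoate | C=C[C@H](C)[C@@H](OOC(C)(C)OC)CC/C(C)=C/C(=O)OC | intermediate
10 | (2E,6S,7S)‑6‑[(2‑methoxypropan‑2‑yl)peroxy]‑3,7‑dimethylnona‑2,8‑dien‑1‑ol | C=C[C@H](C)[C@@H](OOC(C)(C)OC)CC/C(C)=C/CO | intermediate
11 | [(2R,3R)‑3‑{(3S,4S)‑3‑[(2‑methoxypropan‑2‑yl)peroxy]‑4‑methylhex‑5‑en‑1‑yl}‑3‑methyloxiran‑2‑yl]methanol | C=C[C@H](C)[C@@H](OOC(C)(C)OC)CC[C@@]1(C)O[C@@H]1CO | intermediate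
12 | (1R)‑1‑{(3S,6S)‑6‑[(2S)‑but‑3‑en‑2‑yl]‑3‑methyl‑1,2‑dioxan‑3‑yl}ethane‑1,2‑diol | C=C[C@H](C)[C@@H]1CC[C@@](C)([C@H](O)CO)OO1 | intermediate
13 | (2R)‑2‑{(3S,6S)‑6‑[(1R)‑1,2‑dihydroxyethyl]‑6‑methyl‑1,2‑dioxan‑3‑yl}propanal | O=C[C@H](C)[C@@H]1CC[C@@](C)([C@H](O)CO)OO1 | intermediate
14 | (2R)‑2‑{(3S,6S)‑6‑[(1R)‑1,2‑dihydroxyethyl]‑6‑methyl‑1,2‑dioxan‑3‑yl}propanoic acid | OC(=O)[C@H](C)[C@@H]1CC[C@@](C)([C@H](O)CO)OO1 | intermediate
15 | methyl (2R)‑2‑{(3S,6S)‑6‑[(1R)‑1,2‑dihydroxyethyl]‑6‑methyl‑1,2‑dioxan‑3‑yl}propanoate | COC(=O)[C@H](C)[C@@H]1CC[C@@](C)([C@H](O)CO)OO1 | intermediate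
16 | methyl (2R)‑2‑[(3S,6S)‑6‑formyl‑6‑methyl‑1,2‑dioxan‑3‑yl]propanoate | COC(=O)[C@H](C)[C@@H]1CC[C@@](C)(C=O)OO1 | intermediate
17 | 3‑methylbutan‑2‑one | CC(=O)C(C)C | starting material
18 | methyl acrylate | C=CC(=O)OC | starting material
19 | 4,4‑dimethylcyclohexane‑1,3‑dione | CC1(C)CCC(=O)CC1=O | intermediate
20 | 2,4,4‑trimethylcyclohexane‑1,3‑dione | CC1C(=O)CCC(C)(C)C1=O | intermediate
21 | 3‑isobutoxy‑2,6,6‑trimethylcyclohex‑2‑en‑1‑one | CC(C)COC1=C(C)C(=O)C(C)(C)CC1 | intermediate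
22 | 3‑[(methoxymethoxy)methyl]‑2,4,4‑trimethylcyclohex‑2‑en‑1‑one | COCOCC1=C(C)C(=O)CCC1(C)C | intermediate
23 | 3‑(hydroxymethyl)‑2,4,4‑trimethylcyclohex‑2‑en‑1‑one | OCC1=C(C)C(=O)CCC1(C)C | intermediate
24 | 3‑(bromomethyl)‑2,4,4‑trimethylcyclohex‑2‑en‑1‑one | BrCC1=C(C)C(=O)CCC1(C)C | intermediate
25 | diethyl [(2,6,6‑trimethyl‑3‑oxocyclohex‑1‑en‑1‑yl)methyl]phosphonate | CCOP(=O)(OCC)CC1=C(C)C(=O)CCC1(C)C | intermediate
26 | methyl (2R)‑2‑{(3S,6S)‑6‑methyl‑6‑[(E)‑2‑(2,6,6‑trimethyl‑3‑oxocyclohex‑1‑en‑1‑yl)ethenyl]‑1,2‑dioxan‑3‑yl}propanoate | COC(=O)[C@H](C)[C@@H]1CC[C@@](C)(/C=C/C2=C(C)C(=O)CCC2(C)C)OO1 | intermediate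
27 | methyl diacarnoate A | COC(=O)[C@H](C)[C@@H]1CC[C@@](C)(CCC2=C(C)C(=O)CCC2(C)C)OO1 | target

## Totals

Total step count: 22.
Longest linear sequence: 14 steps (1–4, 6–13, 21, 22), 64% of the total. The other branches are steps 14–20 (7 steps) and step 5 (1 step).

## Three steps most likely to fail

1. **Step 6** (intermolecular peroxide SN2 at a β‑branched secondary mesylate; E2 towards the allylic C7–H competes). Fallback: reverse the order of C–O bond formation. Reduce 6 with DIBAL and epoxidise with the mesylate in place, open the epoxide at the tertiary carbon with ethereal H2O2 and phosphomolybdic acid (inversion) to a tertiary hydroperoxide, then close the ring by intramolecular 6‑exo‑tet displacement of the mesylate (Cs2CO3) to reach the same diol 12.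

2. **Step 9** (acid‑triggered deprotection and 6‑exo epoxide opening at a tertiary centre; Meinwald rearrangement, methanolysis or 7‑endo closure could intervene).

3. **Steps 21–22** (both partners of the olefination are hindered, and the resulting alkene, flanked by a quaternary carbon and a tetrasubstituted diene terminus, may reduce sluggishly or unselectively with diimide). Fallback: form the saturated link directly by B‑alkyl Suzuki coupling. Methylenate 16 to the 6‑vinyl dioxane, hydroborate with 9‑BBN and couple with 3‑iodo‑2,4,4‑trimethylcyclohex‑2‑en‑1‑one (PdCl2(dppf), AsPh3, Cs2CO3). The iodide comes from 21 by stannyl‑anion addition/transposition and iododestannylation. No alkene reduction is then needed.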